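**Plan**

1. Retrosynthesis: the aryl ether C–O bond and the isovalerate C–O bond are cut first. This leaves the cis-diol (1R,3S)-3-(hydroxymethyl)-2,2,4-trimethylcyclohex-4-en-1-ol, the reduced form of the bridged lactone (1S,5R)-2,8,8-trimethyl-6-oxabicyclo[3.2.1]oct-2-en-7-one.
2. Enabling feature: the ring carbon that carries the ester oxygen is homoallylic to the ring C=C (a cyclohex-3-en-1-ol unit). Its oxygen is cis-1,3 to the CH2O-bearing ring carbon across the CMe2 carbon, so this oxygen and the exocyclic carbon can be tied as a five-membered lactone.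
3. The carbocycle is cut between the allylic ring CH2 and the oxygen-bearing carbon. Forward: a lactone-derived acyloxycarbenium ion is attacked by the CH2 terminus of a tertiary allylsilane (intramolecular Hosomi–Sakurai), and loss of silicon puts the C=C between C(CH3) and CH.
4. The allylsilane acid is cut between the future CH(CH2O) carbon and the silicon-bearing carbon: Ireland–Claisen rearrangement of (E)-3-(trimethylsilyl)but-2-enyl 3-cyano-3-methylbutanoate, the nitrile being the latent lactol carbon.
5. Forward order: chain joined by esterification, [3,3] shift, nitrile to hydroxy lactone (five-membered ring), carbocycle closed onto it (six-membered ring), lactone reduced, secondary ester and then coumarin ether installed.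
6. Stereochemistry: absolute configuration comes from the chiral-boron enantioselective Ireland–Claisen step. The CH stereocentre is kept to the end, the silicon-bearing stereocentre is consumed in the ring closure, and the carbinol configuration is dictated by the lactone tether.

Key step: step 6

Assumption: 3-cyano-3-methylbutanoic acid (5) is taken as a catalogue building block; the (4S,5S) antipode of the boron controller is written for step 4, and the (4R,5R) antipode is used instead if its facial sense on this ester proves opposite.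

**Step 1**
Reactants: 1 3-(trimethylsilyl)prop-2-yn-1-ol
Product: 3 (Z)-3-iodo-3-(trimethylsilyl)prop-2-en-1-ol, via cyclic alkenylaluminate 2 (not isolated)
Conditions: NaAlH2(OCH2CH2OMe)2 (Red-Al), Et2O, 0 °C to rt; then I2, THF, −78 to 0 °C
Reagents that add atoms: iodine, [I][I]
Why: Hydroxyl-directed anti hydroalumination of the propargylic alcohol places aluminium on the silicon-bearing carbon inside a five-membered alkoxyaluminate, and iodinolysis of the C–Al bond with retention gives the Z-iodoalkene (iodine cis to CH2OH).

**Step 2**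
Reactants: 3 (Z)-3-iodo-3-(trimethylsilyl)prop-2-en-1-ol
Product: 4 (E)-3-(trimethylsilyl)but-2-en-1-ol
Conditions: Me2CuLi (from MeLi and CuI, excess), Et2O, −20 to 0 °C
Reagents that add atoms: lithium dimethylcuprate (from MeLi and CuI), [Li+].C[Cu-]C
Why: Organocuprate cross-coupling at the alkenyl iodide proceeds with retention of alkene geometry, so methyl ends cis and silicon trans to CH2OH, which is the E-vinylsilane needed for the rearrangement.

**Step 3**
Reactants: 4 (E)-3-(trimethylsilyl)but-2-en-1-ol; 5 3-cyano-3-methylbutanoic acid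
Product: 6 (E)-3-(trimethylsilyl)but-2-en-1-yl 3-cyano-3-methylbutanoate
Conditions: DCC, DMAP (cat.), CH2Cl2, 0 °C to rt
Reagents that add atoms: none
Why: Steglich esterification (carbodiimide activation, DMAP acyl transfer) joins the two fragments without touching the vinylsilane or the nitrile and creates no stereocentre.

**Step 4**
Reactants: 6 (E)-3-(trimethylsilyl)but-2-en-1-yl 3-cyano-3-methylbutanoate
Product: 9 (2S)-3-cyano-3-methyl-2-[(2R)-2-(trimethylsilyl)but-3-en-2-yl]butanoic acid, via boron ketene acetal 7 (not isolated), via boron carboxylate 8 (not isolated)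
Conditions: (4S,5S)-2-bromo-4,5-diphenyl-1,3-bis{[3,5-bis(trifluoromethyl)phenyl]sulfonyl}-1,3,2-diazaborolidine, Et3N, toluene–hexane, −78 °C, then 4 °C; aqueous work-up
Reagents that add atoms: none
Why: Enantioselective boron-enolate Ireland–Claisen rearrangement: amine-assisted enolisation by the chiral bromoborane gives the ketene acetal with the CMe2CN group cis to the allyloxy oxygen, and the chair [3,3] shift across the E-vinylsilane (methyl axial, SiMe3 equatorial) forms the congested C–C bond and sets the adjacent pair as (2S,2'R), the relative configuration following from the two alkene geometries and the absolute sense from the C2-symmetric sulfonamide ligand on boron.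

**Step 5**
Reactants: 9 (2S)-3-cyano-3-methyl-2-[(2R)-2-(trimethylsilyl)but-3-en-2-yl]butanoic acid
Product: 12 (3S)-5-hydroxy-4,4-dimethyl-3-[(2R)-2-(trimethylsilyl)but-3-en-2-yl]oxolan-2-one (both C-5 epimers), via aluminium aldiminate 10 (not isolated), via open-chain aldehyde acid 11 (not isolated)
Conditions: NaH, THF, 0 °C; i-Bu2AlH, toluene, −78 to −30 °C; then 1 M HCl, 0 °C
Reagents that add atoms: water, O
Why: Nitrile-to-aldehyde reduction with i-Bu2AlH stops at the N-aluminio aldimine while the acid is shielded as its sodium carboxylate, and on acidic hydrolysis the 4-oxo acid closes spontaneously to the five-membered hydroxy lactone (ring–chain tautomerism favoured by the gem-dimethyl group), the new hemiacetal centre being of no consequence because it is ionised in the next step.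

**Step 6**
Reactants: 12 (3S)-5-hydroxy-4,4-dimethyl-3-[(2R)-2-(trimethylsilyl)but-3-en-2-yl]oxolan-2-one
Product: 14 (1S,5R)-2,8,8-trimethyl-6-oxabicyclo[3.2.1]oct-2-en-7-one, via acyloxycarbenium ion 13 (not isolated)
Conditions: BF3·OEt2, 2,6-di-tert-butyl-4-methylpyridine (substoichiometric), CH2Cl2, −78 to −20 °C; sat. aq. NaHCO3 wash
Reagents that add atoms: none
Why: BF3 ionises the hemiacetal C–OH of 12 to the five-membered acyloxycarbenium ion 13 (O=C–O+=CH), whose carbon is attacked by the terminal CH2 of the tertiary allylsilane while the C–Si bond, held antiperiplanar, is lost (anti SE2'), so the new C=C lies exactly between the methyl-bearing carbon and the former internal vinyl carbon. The closest known reaction type is the intramolecular Hosomi–Sakurai reaction, that is, allylsilane-terminated cyclisation onto an oxocarbenium or N-acyliminium ion. The six-membered carbocycle closes 6-endo with respect to the vinyl group (both vinyl carbons end in the ring) and exo with respect to the C=O+ bond, which gives the 6-oxabicyclo[3.2.1]octene skeleton. The only new stereocentre, the oxygen-bearing carbon, is controlled by the tether: the cationic carbon and the side-chain-bearing carbon are already linked through O–C(=O), so the C–C bond can form only on the face of the lactone that carries the side chain, and the oxygen necessarily ends cis to the carboxyl carbon (5R with 1S). The step needs bond formation through the CH2 terminus from a chair-like arrangement with SiMe3 axial and anti to the incoming carbon; this is secured by the (2R) configuration of the silicon-bearing carbon set in step 4, by the absence of any β-hydrogen on the neopentyl-type cationic carbon, and by the hindered base that suppresses protodesilylation. Any material that reacts through the open aldehyde form to a trans hydroxy acid cannot lactonise and is removed by the bicarbonate wash.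

**Step 7**
Reactants: 14 (1S,5R)-2,8,8-trimethyl-6-oxabicyclo[3.2.1]oct-2-en-7-one
Product: 15 (1R,3S)-3-(hydroxymethyl)-2,2,4-trimethylcyclohex-4-en-1-ol
Conditions: LiAlH4, THF, 0 °C to rt
Reagents that add atoms: none
Why: LiAlH4 reduction of the lactone to the diol opens the bridge and leaves both stereocentres and the trisubstituted alkene untouched, so the cis relationship fixed in step 6 is carried into the open ring.

**Step 8**
Reactants: 15 (1R,3S)-3-(hydroxymethyl)-2,2,4-trimethylcyclohex-4-en-1-ol
Product: 16 (1R,3S)-3-{[tert-butyl(dimethyl)silyl]oxymethyl}-2,2,4-trimethylcyclohex-4-en-1-ol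
Conditions: TBSCl, imidazole, DMF, 0 °C
Reagents that add atoms: tert-butyldimethylsilyl chloride, CC(C)(C)[Si](C)(C)Cl
Why: Selective silylation of the primary hydroxyl (silyl ether protection), the neopentyl-type secondary hydroxyl being too hindered to react, masks the oxygen so that the cis-1,4-diol cannot close to a bridged ether when the primary carbon is later activated.

**Step 9**
Reactants: 16 (1R,3S)-3-{[tert-butyl(dimethyl)silyl]oxymethyl}-2,2,4-trimethylcyclohex-4-en-1-ol; 17 3-methylbutanoyl chloride
Product: 18 (1R,3S)-3-{[tert-butyl(dimethyl)silyl]oxymethyl}-2,2,4-trimethylcyclohex-4-en-1-yl 3-methylbutanoate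
Conditions: DMAP, Et3N, CH2Cl2, rt
Reagents that add atoms: none
Why: DMAP-catalysed acylation of the hindered secondary alcohol by the acid chloride (nucleophilic acyl substitution) proceeds with retention because no bond to the carbinol carbon is broken.

**Step 10**
Reactants: 18 (1R,3S)-3-{[tert-butyl(dimethyl)silyl]oxymethyl}-2,2,4-trimethylcyclohex-4-en-1-yl 3-methylbutanoate
Product: 19 (1R,3S)-3-(hydroxymethyl)-2,2,4-trimethylcyclohex-4-en-1-yl 3-methylbutanoate
Conditions: HF·pyridine, THF, 0 °C to rt
Reagents that add atoms: none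
Why: Fluoride-induced cleavage of the silyl ether (desilylation) under mildly acidic conditions frees the primary alcohol without hydrolysis or migration of the hindered ester.

**Step 11**
Reactants: 19 (1R,3S)-3-(hydroxymethyl)-2,2,4-trimethylcyclohex-4-en-1-yl 3-methylbutanoate; 20 7-hydroxy-2H-chromen-2-one (umbelliferone)
Product: 21 (1R,3S)-2,2,4-trimethyl-3-{[(2-oxo-2H-chromen-7-yl)oxy]methyl}cyclohex-4-en-1-yl 3-methylbutanoate
Conditions: PPh3, DIAD, THF, 0 °C to rt
Reagents that add atoms: none
Why: Mitsunobu etherification: the acidic phenol (pKa about 8) is joined to the primary carbon by SN2 displacement of the alkoxyphosphonium ion at a non-stereogenic CH2, now with no free hydroxyl left to compete, and the ester and both stereocentres are unaffected.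

**Compound list**

1 | 3-(trimethylsilyl)prop-2-yn-1-ol | C[Si](C)(C)C#CCO | starting material
2 | sodium 2,2-bis(2-methoxyethoxy)-3-(trimethylsilyl)-2,5-dihydro-1,2-oxaaluminol-2-uide (cyclic alkenylaluminate) | C[Si](C)(C)C1=CCO[Al-]1(OCCOC)OCCOC.[Na+] | intermediate
3 | (Z)-3-iodo-3-(trimethylsilyl)prop-2-en-1-ol | OC/C=C(\I)[Si](C)(C)C | intermediate
4 | (E)-3-(trimethylsilyl)but-2-en-1-ol | OC/C=C(\C)[Si](C)(C)C | intermediate
5 | 3-cyano-3-methylbutanoic acid | N#CC(C)(C)CC(=O)O | starting material
6 | (E)-3-(trimethylsilyl)but-2-en-1-yl 3-cyano-3-methylbutanoate | N#CC(C)(C)CC(=O)OC/C=C(\C)[Si](C)(C)C | intermediate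
7 | boron ketene acetal of 6 on the (4S,5S)-diazaborolidine (C-3 substituent cis to the allyloxy oxygen) | N#CC(C)(C)/C=C(\OC/C=C(\C)[Si](C)(C)C)OB1N(S(=O)(=O)c2cc(cc(c2)C(F)(F)F)C(F)(F)F)[C@@H](c2ccccc2)[C@H](c2ccccc2)N1S(=O)(=O)c1cc(cc(c1)C(F)(F)F)C(F)(F)F | intermediate
8 | (4S,5S)-diazaborolidin-2-yl ester of acid 9 (boron carboxylate) | N#CC(C)(C)[C@H]([C@@](C)(C=C)[Si](C)(C)C)C(=O)OB1N(S(=O)(=O)c2cc(cc(c2)C(F)(F)F)C(F)(F)F)[C@@H](c2ccccc2)[C@H](c2ccccc2)N1S(=O)(=O)c1cc(cc(c1)C(F)(F)F)C(F)(F)F | intermediate
9 | (2S)-3-cyano-3-methyl-2-[(2R)-2-(trimethylsilyl)but-3-en-2-yl]butanoic acid | N#CC(C)(C)[C@H]([C@@](C)(C=C)[Si](C)(C)C)C(=O)O | intermediate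
10 | sodium (2S)-4-[(diisobutylalumanyl)imino]-3,3-dimethyl-2-[(2R)-2-(trimethylsilyl)but-3-en-2-yl]butanoate (aluminium aldiminate) | CC(C)C[Al](CC(C)C)N=CC(C)(C)[C@H]([C@@](C)(C=C)[Si](C)(C)C)C(=O)[O-].[Na+] | intermediate
11 | (2S)-3,3-dimethyl-4-oxo-2-[(2R)-2-(trimethylsilyl)but-3-en-2-yl]butanoic acid (open-chain aldehyde acid) | O=CC(C)(C)[C@H]([C@@](C)(C=C)[Si](C)(C)C)C(=O)O | intermediate
12 | (3S)-5-hydroxy-4,4-dimethyl-3-[(2R)-2-(trimethylsilyl)but-3-en-2-yl]oxolan-2-one (both C-5 epimers) | OC1OC(=O)[C@@H]([C@@](C)(C=C)[Si](C)(C)C)C1(C)C | intermediate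
13 | (3S)-4,4-dimethyl-2-oxo-3-[(2R)-2-(trimethylsilyl)but-3-en-2-yl]-3,4-dihydro-2H-furan-1-ium (cyclic acyloxycarbenium ion) | O=C1[O+]=CC(C)(C)[C@@H]1[C@@](C)(C=C)[Si](C)(C)C | intermediate
14 | (1S,5R)-2,8,8-trimethyl-6-oxabicyclo[3.2.1]oct-2-en-7-one | CC1=CC[C@H]2OC(=O)[C@@H]1C2(C)C | intermediate
15 | (1R,3S)-3-(hydroxymethyl)-2,2,4-trimethylcyclohex-4-en-1-ol | CC1=CC[C@@H](O)C(C)(C)[C@H]1CO | intermediate
16 | (1R,3S)-3-{[tert-butyl(dimethyl)silyl]oxymethyl}-2,2,4-trimethylcyclohex-4-en-1-ol | CC1=CC[C@@H](O)C(C)(C)[C@H]1CO[Si](C)(C)C(C)(C)C | intermediate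
17 | 3-methylbutanoyl chloride | CC(C)CC(=O)Cl | starting material
18 | (1R,3S)-3-{[tert-butyl(dimethyl)silyl]oxymethyl}-2,2,4-trimethylcyclohex-4-en-1-yl 3-methylbutanoate | CC1=CC[C@@H](OC(=O)CC(C)C)C(C)(C)[C@H]1CO[Si](C)(C)C(C)(C)C | intermediate
19 | (1R,3S)-3-(hydroxymethyl)-2,2,4-trimethylcyclohex-4-en-1-yl 3-methylbutanoate | CC1=CC[C@@H](OC(=O)CC(C)C)C(C)(C)[C@H]1CO | intermediate
20 | 7-hydroxy-2H-chromen-2-one (umbelliferone) | O=c1ccc2ccc(O)cc2o1 | starting material
21 | (1R,3S)-2,2,4-trimethyl-3-{[(2-oxo-2H-chromen-7-yl)oxy]methyl}cyclohex-4-en-1-yl 3-methylbutanoate | CC1=CC[C@@H](OC(=O)CC(C)C)C(C)(C)[C@H]1COc1ccc2ccc(=O)oc2c1 | target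

**Step count and risks**

Total steps: 11. Longest linear sequence: 11 steps (1 to 21).

Most likely to fail:

Step 4. Enolisation of the β-quaternary ester by the bulky chiral bromoborane may be sluggish or unselective, so that the rearrangement stalls or enantiofacial control is eroded. Fallback: setting out from 6, a lithium-enolate Ireland–Claisen rearrangement (LiN(i-Pr)2, THF, −78 °C; Me3SiCl; warm to rt) would proceed through the trimethylsilyl ketene acetal F1 to the racemic trimethylsilyl ester F2. Aqueous work-up would give the racemic acid F3 of the same relative configuration. This is resolved by crystallisation with one antipode of 1-phenylethanamine as the 1-phenylethanaminium salt F4 (the antipode used is the one that gives the less soluble salt of the wanted acid). Acidification returns to the route at 9.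

Step 6. The tertiary allylsilane may be protonated by the acid released on ionisation (loss of silicon before the C–C bond forms), or the substrate may react through its open aldehyde form without tether control. Fallback: setting out from 12, alkylation of the ring-opened carboxylate (MeI, K2CO3, DMF) would give the methyl ester aldehyde F5. SnCl4 in CH2Cl2 at −78 °C would close the same bond by Hosomi–Sakurai addition to the free aldehyde, which releases no protic by-product, and give the hydroxy ester F6 as a mixture at the carbinol carbon. Swern oxidation would give the ketone F7. LiAlH4 reduction (hydride delivered axially, alcohol equatorial and cis to the equatorial CH2OH, ester reduced in the same operation) comes back to the route at 15.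

Step 5. The carboxylate may be over-reduced, or reduction of the hindered tertiary nitrile may stop short. Fallback: setting out from 9, the acid would first be masked as the triisopropylsilyl ester F8 (i-Pr3SiCl, imidazole, CH2Cl2). The nitrile alone is then reduced with i-Bu2AlH at −78 °C to the aluminium aldiminate F9. The aqueous HCl work-up hydrolyses the aldimine and the silyl ester together and comes back to the route at 12.

**Further compounds**

F1 | step 4 | trimethylsilyl ketene acetal of 6 (C-3 substituent cis to the allyloxy oxygen) | N#CC(C)(C)/C=C(\OC/C=C(\C)[Si](C)(C)C)O[Si](C)(C)C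
F2 | step 4 | racemic trimethylsilyl (2S*)-3-cyano-3-methyl-2-[(2R*)-2-(trimethylsilyl)but-3-en-2-yl]butanoate | N#CC(C)(C)[C@H]([C@@](C)(C=C)[Si](C)(C)C)C(=O)O[Si](C)(C)C.N#CC(C)(C)[C@@H]([C@](C)(C=C)[Si](C)(C)C)C(=O)O[Si](C)(C)C
F3 | step 4 | racemic (2S*)-3-cyano-3-methyl-2-[(2R*)-2-(trimethylsilyl)but-3-en-2-yl]butanoic acid | N#CC(C)(C)[C@H]([C@@](C)(C=C)[Si](C)(C)C)C(=O)O.N#CC(C)(C)[C@@H]([C@](C)(C=C)[Si](C)(C)C)C(=O)O
F4 | step 4 | 1-phenylethanaminium (2S)-3-cyano-3-methyl-2-[(2R)-2-(trimethylsilyl)but-3-en-2-yl]butanoate (amine stereocentre left unspecified in the SMILES) | N#CC(C)(C)[C@H]([C@@](C)(C=C)[Si](C)(C)C)C(=O)[O-].CC([NH3+])c1ccccc1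
F5 | step 6 | methyl (2S)-3,3-dimethyl-4-oxo-2-[(2R)-2-(trimethylsilyl)but-3-en-2-yl]butanoate | O=CC(C)(C)[C@H]([C@@](C)(C=C)[Si](C)(C)C)C(=O)OC
F6 | step 6 | methyl (1S)-5-hydroxy-2,6,6-trimethylcyclohex-2-ene-1-carboxylate (both C-5 epimers) | CC1=CCC(O)C(C)(C)[C@H]1C(=O)OC
F7 | step 6 | methyl (1S)-2,6,6-trimethyl-5-oxocyclohex-2-ene-1-carboxylate | CC1=CCC(=O)C(C)(C)[C@H]1C(=O)OC
F8 | step 5 | triisopropylsilyl (2S)-3-cyano-3-methyl-2-[(2R)-2-(trimethylsilyl)but-3-en-2-yl]butanoate | N#CC(C)(C)[C@H]([C@@](C)(C=C)[Si](C)(C)C)C(=O)O[Si](C(C)C)(C(C)C)C(C)C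
F9 | step 5 | triisopropylsilyl (2S)-4-[(diisobutylalumanyl)imino]-3,3-dimethyl-2-[(2R)-2-(trimethylsilyl)but-3-en-2-yl]butanoate | CC(C)C[Al](CC(C)C)N=CC(C)(C)[C@H]([C@@](C)(C=C)[Si](C)(C)C)C(=O)O[Si](C(C)C)(C(C)C)C(C)C
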